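**Plan**

Locants in the text are chamigrane locants: C6 is the spiro carbon, ring B is C1–C6 (methyl C15 on C3), ring A is C6–C11 (C12/C13 on C11, C14 on C7).
Retrosynthesis: C7=C14 (methylenation), then C3–Cl (from a temporary C3–O–C7 ether bridge over the C2=C3 alkene), then C1–C6 and C2–C3 together (key step), then C5–C6 (Michael addition), C6–C11 (bromonium cyclisation) and C8–C9 (dianion alkylation).
Forward: ring A is closed first from an acyclic β-keto ester, the C5–C4–C3(=O)–C15 arm is added, ring B then arises in one operation from a C6 carboxylic acid, a vinylphosphonium salt (C1–C2) and the C3 ketone, and the ring B halogens come last.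
Enabling feature: C6 is an all-carbon quaternary centre between the gem-dimethyl carbon C11 and the oxygenated precursor of C7, and the methyl-bearing C3 lies 1,4 to it across ring B, so a tertiary C6 radical and a C3 methyl ketone can be joined by a two-carbon vinylphosphonium unit.
Stereochemistry: C10 comes from a catalytic enantioselective bromochlorination of prenol and is carried through a bromonium ion; C6 from axial radical attack anti to the axial C11 methyl; C2 and C3 from a bromoetherification whose face is fixed by the C7 oxygen, followed by chloride opening with retention.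

Key step: step 9

Remark: the ester-bearing carbon C6 (compounds 7 and 9–13) and the carbinol carbon C7 (compounds 11–13 and 15–18) are carried as epimer mixtures and left open in the SMILES. C6 becomes a planar radical in step 9 and C7 is erased in step 12. Both C7 epimers are expected to close the ether in step 10, the one with hydroxyl cis to bromine through the flipped chair of ring A. Names in the lists are systematic and use their own locants.

Step 1
Reactants: 1 prenol (3-methylbut-2-en-1-ol)
Product: 2 (S)-2-bromo-3-chloro-3-methylbutan-1-ol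
Conditions: NBS, ClTi(OiPr)3, chiral tridentate Schiff-base ligand (20 mol %, the enantiomer that gives (S)-2), hexane, −20 °C
Reagents that add atoms: N-bromosuccinimide, O=C1CCC(=O)N1Br; chlorotitanium triisopropoxide, CC(C)O[Ti](Cl)(OC(C)C)OC(C)C
Why: Titanium-alkoxide-directed catalytic enantioselective bromochlorination of an allylic alcohol, in which the ligand-bound titanium alkoxide delivers chloride anti to the bromonium ion at the tertiary carbon (Markovnikov) and so sets the C–Br stereocentre that becomes C10.

Step 2
Reactants: 2 (S)-2-bromo-3-chloro-3-methylbutan-1-ol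
Product: 3 (S)-2-bromo-3-chloro-3-methylbutyl trifluoromethanesulfonate
Conditions: Tf2O, 2,6-lutidine, CH2Cl2, −78 °C, used at once
Reagents that add atoms: triflic anhydride, FC(F)(F)S(=O)(=O)OS(=O)(=O)C(F)(F)F
Why: O-Sulfonylation of the primary alcohol with a non-nucleophilic base does not touch the stereocentre and gives an electrophile reactive enough for carbanion alkylation at −78 °C.

Step 3
Reactants: 3 (S)-2-bromo-3-chloro-3-methylbutyl trifluoromethanesulfonate; 4 allyl acetoacetate
Product: 6 allyl (6S)-6-bromo-7-chloro-7-methyl-3-oxooctanoate, via acetoacetate dianion 5 (not isolated)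
Conditions: 4, NaH then n-BuLi, THF, 0 °C; then 3, −78 °C; 1 M HCl quench
Reagents that add atoms: none
Why: γ-Alkylation of the acetoacetate dianion (Weiler alkylation) takes place at the more reactive terminal carbanion, which displaces the primary triflate at low temperature faster than it can eliminate HBr, and forms C8–C9.

Step 4
Reactants: 6 allyl (6S)-6-bromo-7-chloro-7-methyl-3-oxooctanoate
Product: 7 allyl (3S)-3-bromo-2,2-dimethyl-6-oxocyclohexane-1-carboxylate
Conditions: (CF3)2CHOH, 25 °C
Reagents that add atoms: none
Why: Solvolysis of the tertiary chloride in the ionising, non-nucleophilic solvent is assisted by the neighbouring bromine, and the bromonium ion is opened at its tertiary carbon by the enol of the β-keto ester (bromonium-ion-induced cation–olefin cyclisation), which closes ring A (C6–C11) and carries C10 over unchanged because no alkene is present to shuttle bromine.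

Step 5
Reactants: 7 allyl (3S)-3-bromo-2,2-dimethyl-6-oxocyclohexane-1-carboxylate; 8 methyl vinyl ketone (but-3-en-2-one)
Product: 9 allyl (3S)-3-bromo-2,2-dimethyl-6-oxo-1-(3-oxobutyl)cyclohexane-1-carboxylate
Conditions: FeCl3·6H2O (5 mol %), CH2Cl2, 25 °C
Reagents that add atoms: none
Why: Iron-trichloride-catalysed Michael addition of the cyclic β-keto ester goes through the chelated enol and not a free enolate, so the quaternary C6 with the C5–C4–C3(=O)–C15 arm forms without 1,3-displacement of the C10 bromide.

Step 6
Reactants: 9 allyl (3S)-3-bromo-2,2-dimethyl-6-oxo-1-(3-oxobutyl)cyclohexane-1-carboxylate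
Product: 10 allyl (3S)-3-bromo-2,2-dimethyl-1-[2-(2-methyl-1,3-dioxolan-2-yl)ethyl]-6-oxocyclohexane-1-carboxylate
Conditions: (TMSOCH2)2, TMSOTf (5 mol %), CH2Cl2, −78 °C
Reagents that add atoms: 1,2-bis(trimethylsilyloxy)ethane, C[Si](C)(C)OCCO[Si](C)(C)C
Why: Noyori ketalisation at low temperature protects the unhindered methyl ketone and leaves the ring ketone, which is flanked by the quaternary carbon, untouched.

Step 7
Reactants: 10 allyl (3S)-3-bromo-2,2-dimethyl-1-[2-(2-methyl-1,3-dioxolan-2-yl)ethyl]-6-oxocyclohexane-1-carboxylate
Product: 11 allyl (3S)-3-bromo-6-hydroxy-2,2-dimethyl-1-[2-(2-methyl-1,3-dioxolan-2-yl)ethyl]cyclohexane-1-carboxylate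
Conditions: NaBH4, MeOH, 0 °C
Reagents that add atoms: none
Why: Borohydride reduction of the only free ketone gives the C7 carbinol, which turns the β-keto ester into a β-hydroxy ester so that later decarboxylation gives a nucleophilic alkyl radical and not an enol, and supplies the oxygen needed in step 10.

Step 8
Reactants: 11 allyl (3S)-3-bromo-6-hydroxy-2,2-dimethyl-1-[2-(2-methyl-1,3-dioxolan-2-yl)ethyl]cyclohexane-1-carboxylate
Product: 13 (3S)-3-bromo-6-hydroxy-2,2-dimethyl-1-(3-oxobutyl)cyclohexane-1-carboxylic acid, via dioxolane acid 12 (not isolated)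
Conditions: Pd(PPh3)4 (5 mol %), morpholine, THF, 25 °C; then 1 M HCl, THF/H2O, 25 °C
Reagents that add atoms: water, O
Why: Allyl transfer from the ester to morpholine by zerovalent palladium frees the hindered acid without saponification, and aqueous acid then hydrolyses the dioxolane (acetal hydrolysis) without affecting the secondary bromide.

Step 9
Reactants: 13 (3S)-3-bromo-6-hydroxy-2,2-dimethyl-1-(3-oxobutyl)cyclohexane-1-carboxylic acid; 14 vinyltriphenylphosphonium bromide
Product: 16 (4S,6R)-4-bromo-5,5,9-trimethylspiro[5.5]undec-8-en-1-ol, via phosphorus ylide 15 (not isolated)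
Conditions: 4CzIPN (2 mol %), Cs2CO3 (2 equiv), DMSO, 450 nm LEDs, 25 °C; then 40 °C, dark
Reagents that add atoms: none
Why: Proposed new method: the excited photocatalyst oxidises the caesium carboxylate of 13, loss of CO2 gives the tertiary C6 radical, this adds to the CH2 terminus of 14 (Giese addition, C1–C6), the α-phosphonio radical is reduced by the photocatalyst radical anion to ylide 15, and 15 olefinates the tethered C3 methyl ketone (C2=C3). The closest known reaction type is the photoredox decarboxylative radical–polar crossover three-component Wittig olefination of carboxylic acids, vinylphosphonium salts and carbonyl compounds; new here are the intramolecular ketone partner and the fully substituted radical next to a quaternary carbon. Ring B is closed in the Wittig step by 6-exo-trig attack of the ylide carbon C2 on the C3 carbonyl, whereas the C1–C6 bond is formed intermolecularly. The only new stereocentre, C6, is set in the radical addition: ring A reacts as the chair with equatorial C10–Br, and the acceptor approaches axially, anti to the axial C11 methyl that shields the other face, so that C1 ends trans and C5 cis to bromine as in the target. The step needs addition to outrun hydrogen abstraction and needs the bromide and the ketone to survive; polarity matching of the nucleophilic tertiary radical with the cationic acceptor secures the first, and the second follows because a radical, unlike the C6 enolate, does not displace the C10 bromide and because the ylide forms under conditions too mild to enolise the methyl ketone.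

Step 10
Reactants: 16 (4S,6R)-4-bromo-5,5,9-trimethylspiro[5.5]undec-8-en-1-ol
Product: 17 bridged bromo ether (2,10-dibromo-3,7-epoxy-14-norchamigrane in chamigrane locants; C2, C3, C6 and C10 arranged as in 20)
Conditions: NBS, CH2Cl2, 0 °C, dark
Reagents that add atoms: N-bromosuccinimide, O=C1CCC(=O)N1Br
Why: Bromoetherification in the manner of the closure of α-terpineol to a bromocineole: the C7 oxygen can reach only the tertiary C3 and only on the ring B face that carries C7 (2-oxabicyclo[2.2.2]octane, Markovnikov), so the bromonium ion must lie on the opposite face and bromine ends on C2 anti to oxygen and cis to C11.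

Step 11
Reactants: 17 bridged bromo ether
Product: 18 (4S,6R,8S,9S)-4,8-dibromo-9-chloro-5,5,9-trimethylspiro[5.5]undecan-1-ol
Conditions: BCl3 (1.2 equiv), CH2Cl2, −78 to −40 °C; then H2O
Reagents that add atoms: boron trichloride, ClB(Cl)Cl
Why: Lewis-acid cleavage of the ether at its tertiary C3–O bond is assisted by the antiperiplanar C2 bromine, and the bromonium ion pair collapses by chloride transfer from boron to C3 on the face that oxygen has just left, so that C3–Cl forms with overall retention (double inversion) and trans to C2–Br while the secondary, neopentyl-like C7–O bond stays intact.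

Step 12
Reactants: 18 (4S,6R,8S,9S)-4,8-dibromo-9-chloro-5,5,9-trimethylspiro[5.5]undecan-1-ol
Product: 19 (4S,6R,8S,9S)-4,8-dibromo-9-chloro-5,5,9-trimethylspiro[5.5]undecan-1-one
Conditions: Dess–Martin periodinane, CH2Cl2, 25 °C
Reagents that add atoms: none
Why: Dess–Martin oxidation of the hindered secondary alcohol under near-neutral conditions converges both C7 epimers on one ketone without touching the halides.

Step 13
Reactants: 19 (4S,6R,8S,9S)-4,8-dibromo-9-chloro-5,5,9-trimethylspiro[5.5]undecan-1-one
Product: 20 (2S,6S,8S,9S)-2,8-dibromo-9-chloro-1,1,9-trimethyl-5-methylidenespiro[5.5]undecane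
Conditions: Cp2TiMe2, toluene, 65 °C, dark
Reagents that add atoms: dimethyltitanocene, C[Ti](C)(C1C=CC=C1)C1C=CC=C1
Why: Petasis methylenation through the non-basic titanocene methylidene converts the hindered, enolisable ketone into the C7=C14 alkene without base-induced loss of HCl or HBr.

**Compound list**

1 | prenol (3-methylbut-2-en-1-ol) | CC(C)=CCO | starting material
2 | (S)-2-bromo-3-chloro-3-methylbutan-1-ol | OC[C@H](Br)C(C)(C)Cl | intermediate
3 | (S)-2-bromo-3-chloro-3-methylbutyl trifluoromethanesulfonate | FC(F)(F)S(=O)(=O)OC[C@H](Br)C(C)(C)Cl | intermediate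
4 | allyl acetoacetate (prop-2-en-1-yl 3-oxobutanoate) | CC(=O)CC(=O)OCC=C | starting material
5 | sodium lithium dianion of allyl acetoacetate | [Na+].[Li+].[CH2-]C(=O)[CH-]C(=O)OCC=C | intermediate
6 | allyl (6S)-6-bromo-7-chloro-7-methyl-3-oxooctanoate | C=CCOC(=O)CC(=O)CC[C@H](Br)C(C)(C)Cl | intermediate
7 | allyl (3S)-3-bromo-2,2-dimethyl-6-oxocyclohexane-1-carboxylate (C1 epimers and enol form) | C=CCOC(=O)C1C(=O)CC[C@H](Br)C1(C)C | intermediate
8 | methyl vinyl ketone (but-3-en-2-one) | CC(=O)C=C | starting material
9 | allyl (3S)-3-bromo-2,2-dimethyl-6-oxo-1-(3-oxobutyl)cyclohexane-1-carboxylate (C1 epimers) | C=CCOC(=O)C1(CCC(C)=O)C(=O)CC[C@H](Br)C1(C)C | intermediate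
10 | allyl (3S)-3-bromo-2,2-dimethyl-1-[2-(2-methyl-1,3-dioxolan-2-yl)ethyl]-6-oxocyclohexane-1-carboxylate (C1 epimers) | C=CCOC(=O)C1(CCC2(C)OCCO2)C(=O)CC[C@H](Br)C1(C)C | intermediate
11 | allyl (3S)-3-bromo-6-hydroxy-2,2-dimethyl-1-[2-(2-methyl-1,3-dioxolan-2-yl)ethyl]cyclohexane-1-carboxylate (C1 and C6 epimers) | C=CCOC(=O)C1(CCC2(C)OCCO2)C(O)CC[C@H](Br)C1(C)C | intermediate
12 | (3S)-3-bromo-6-hydroxy-2,2-dimethyl-1-[2-(2-methyl-1,3-dioxolan-2-yl)ethyl]cyclohexane-1-carboxylic acid (C1 and C6 epimers) | OC(=O)C1(CCC2(C)OCCO2)C(O)CC[C@H](Br)C1(C)C | intermediate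
13 | (3S)-3-bromo-6-hydroxy-2,2-dimethyl-1-(3-oxobutyl)cyclohexane-1-carboxylic acid (C1 and C6 epimers; open form, in equilibrium with its lactol) | OC(=O)C1(CCC(C)=O)C(O)CC[C@H](Br)C1(C)C | intermediate
14 | vinyltriphenylphosphonium bromide | C=C[P+](c1ccccc1)(c1ccccc1)c1ccccc1.[Br-] | starting material
15 | 4-{(3S)-3-bromo-6-hydroxy-2,2-dimethyl-1-[2-(triphenylphosphoranylidene)ethyl]cyclohexyl}butan-2-one (quaternary carbon as in 16, carbinol epimers) | OC1CC[C@H](Br)C(C)(C)[C@@]1(CCC(C)=O)CC=P(c1ccccc1)(c1ccccc1)c1ccccc1 | intermediate
16 | (4S,6R)-4-bromo-5,5,9-trimethylspiro[5.5]undec-8-en-1-ol (C1 epimers) | OC1CC[C@H](Br)C(C)(C)[C@]12CCC(C)=CC2 | intermediate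
17 | bridged bromo ether, 2,10-dibromo-3,7-epoxy-14-norchamigrane (chamigrane locants; Br on C2 anti to the ether oxygen on C3; C2, C3, C6, C10 arranged as in 20; C7 epimers) | O3C1CC[C@H](Br)C(C)(C)[C@]12CC[C@@]3(C)[C@@H](Br)C2 | intermediate
18 | (4S,6R,8S,9S)-4,8-dibromo-9-chloro-5,5,9-trimethylspiro[5.5]undecan-1-ol (C1 epimers) | OC1CC[C@H](Br)C(C)(C)[C@]12CC[C@](C)(Cl)[C@@H](Br)C2 | intermediate
19 | (4S,6R,8S,9S)-4,8-dibromo-9-chloro-5,5,9-trimethylspiro[5.5]undecan-1-one | O=C1CC[C@H](Br)C(C)(C)[C@]12CC[C@](C)(Cl)[C@@H](Br)C2 | intermediate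
20 | (2S,6S,8S,9S)-2,8-dibromo-9-chloro-1,1,9-trimethyl-5-methylidenespiro[5.5]undecane | C=C1CC[C@H](Br)C(C)(C)[C@]12CC[C@](C)(Cl)[C@@H](Br)C2 | target

**Step count and risks**

Total steps: 13. Longest linear sequence: 13 steps (1 to 20).

Steps most likely to fail:

Step 9 (Proposed new method). The congested C6 radical may abstract hydrogen or dimerise faster than it adds, the ylide may be protonated before it closes the ring, or the facial selectivity at C6 may be poor. Fallback with known chemistry, from 7 back to 16: Mannich alkylation of 7 with dimethylmethylideneammonium iodide (CH2Cl2, 40 °C) should give allyl (3S)-3-bromo-1-[(dimethylamino)methyl]-2,2-dimethyl-6-oxocyclohexane-1-carboxylate F1. Pd(PPh3)4 and morpholine in THF remove the allyl group, and the β-keto acid loses CO2 and dimethylamine to give (4S)-4-bromo-3,3-dimethyl-2-methylidenecyclohexan-1-one F2. A Diels–Alder reaction of F2 with isoprene (Me2AlCl, CH2Cl2, −78 to −20 °C), with the diene approaching anti to the axial methyl, should give (4S,6R)-4-bromo-5,5,9-trimethylspiro[5.5]undec-8-en-1-one F3. NaBH4 in MeOH then returns 16.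

Step 11. The bromonium ion pair may lose a proton (elimination) or take up chloride at the secondary C2 with migration of bromine, instead of collapsing at C3. Fallback from 16 back to 18, replacing the ether bridge by intermolecular halide capture: acetylation of 16 (Ac2O, DMAP, Et3N) gives (4S,6R)-4-bromo-5,5,9-trimethylspiro[5.5]undec-8-en-1-yl acetate F4. Anti-Markovnikov-free bromochlorination with Bu4NBrCl2 (CH2Cl2, 0 °C) should give both trans-diaxial adducts, from which (4S,6R,8S,9S)-4,8-dibromo-9-chloro-5,5,9-trimethylspiro[5.5]undecan-1-yl acetate F5 is separated. Reductive removal of the acetate with i-Bu2AlH (CH2Cl2, −78 °C) returns 18.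

Step 5. Conjugate addition at the carbon between the gem-dimethyl centre and the ketone may be slow or reversible, or the enol may close onto the C10 bromide in a 1,3-fashion. Fallback from 6 back to 9, forming the quaternary carbon in the ring closure instead: Michael addition of the unhindered acyclic β-keto ester 6 to methyl vinyl ketone (FeCl3·6H2O, CH2Cl2) gives allyl (6S)-6-bromo-7-chloro-7-methyl-3-oxo-2-(3-oxobutyl)octanoate F6. Solvolysis of F6 in (CF3)2CHOH then closes ring A through the bromonium ion and gives 9 directly.

Further compounds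
F1 | step 9 | allyl (3S)-3-bromo-1-[(dimethylamino)methyl]-2,2-dimethyl-6-oxocyclohexane-1-carboxylate | C=CCOC(=O)C1(CN(C)C)C(=O)CC[C@H](Br)C1(C)C
F2 | step 9 | (4S)-4-bromo-3,3-dimethyl-2-methylidenecyclohexan-1-one | C=C1C(=O)CC[C@H](Br)C1(C)C
F3 | step 9 | (4S,6R)-4-bromo-5,5,9-trimethylspiro[5.5]undec-8-en-1-one | O=C1CC[C@H](Br)C(C)(C)[C@]12CCC(C)=CC2
F4 | step 11 | (4S,6R)-4-bromo-5,5,9-trimethylspiro[5.5]undec-8-en-1-yl acetate | CC(=O)OC1CC[C@H](Br)C(C)(C)[C@]12CCC(C)=CC2
F5 | step 11 | (4S,6R,8S,9S)-4,8-dibromo-9-chloro-5,5,9-trimethylspiro[5.5]undecan-1-yl acetate | CC(=O)OC1CC[C@H](Br)C(C)(C)[C@]12CC[C@](C)(Cl)[C@@H](Br)C2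
F6 | step 5 | allyl (6S)-6-bromo-7-chloro-7-methyl-3-oxo-2-(3-oxobutyl)octanoate | C=CCOC(=O)C(CCC(C)=O)C(=O)CC[C@H](Br)C(C)(C)Cl
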